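**Retrosynthetic overview**
1. Ring B (seven-membered) is closed last: the C8=C9 alkene comes from ring-closing metathesis of a ring A cyclopentane carrying a C6 anisoate/methallyl arm and a C10 angelate/vinyl arm.
2. The C10–O bond and the C10 stereocentre are made in one step by a rhodium-catalysed, redox-neutral addition of angelic acid to a propargyl group on quaternary C1 (new method).
3. The C6 anisoate comes from chemoselective acylation of a diol; the C4 carbinol from isopropyl addition to the ring A ketone.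
4. C1, C5 and C6 come from a one-pot copper-catalysed asymmetric conjugate methylation / aluminium-enolate aldol of a 3-propargylcyclopentenone with 3-methylbut-3-enal.
5. Ring A is bought as 3-ethoxycyclopent-2-enone; only ring B is constructed.

Assumption: the SMILES is read as (1S,4R,5S,6S,10R) in daucane numbering (trans ring fusion, 4β-OH, 6α- and 10α-acyloxy, Z-angelate); this numbering is used for all intermediates.

**Step 1**
Reactants: 1 3-methylbut-3-en-1-ol
Product: 2 3-methylbut-3-enal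
Conditions: Dess–Martin periodinane (1.1 equiv), CH2Cl2, 0 °C, 1 h; silica plug, solution used at once
Reagents that add atoms: none
Why: Dess–Martin oxidation of the primary homoallylic alcohol under non-basic conditions gives the β,γ-unsaturated aldehyde without moving the double bond into conjugation; no stereocentre is formed.

**Step 2**
Reactants: 3 3-ethoxycyclopent-2-en-1-one; 4 (3-bromoprop-1-yn-1-yl)trimethylsilane
Product: 7 3-[3-(trimethylsilyl)prop-2-yn-1-yl]cyclopent-2-en-1-one, via Grignard reagent 5 (not isolated), via carbinol adduct 6 (not isolated)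
Conditions: 4, Mg, HgCl2 (1 mol %), Et2O, 0 °C; then 3, −78 → 0 °C; then 1 M HCl, 0 °C, 30 min
Reagents that add atoms: water, O
Why: Stork–Danheiser sequence, in which the silyl-capped propargyl Grignard reagent adds 1,2 to the vinylogous ester and acid hydrolysis of the enol ether with loss of water transposes the carbonyl to give the 3-substituted enone; no stereocentre is formed.

**Step 3**
Reactants: 7 3-[3-(trimethylsilyl)prop-2-yn-1-yl]cyclopent-2-en-1-one; 2 3-methylbut-3-enal
Product: 9 (2S,3R)-2-[(1S)-1-hydroxy-3-methylbut-3-en-1-yl]-3-methyl-3-[3-(trimethylsilyl)prop-2-yn-1-yl]cyclopentan-1-one, via aluminium enolate 8 (not isolated)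
Conditions: Me3Al (1.5 equiv), CuTC [Cu(O2C-C4H3S)] (5 mol %), chiral phosphoramidite ligand (10 mol %, enantiomer giving the 3R adduct), Et2O, −30 °C; then 2 (2 equiv), −78 °C; sat. aq. NH4Cl
Reagents that add atoms: trimethylaluminium, C[Al](C)C
Why: Copper-catalysed asymmetric conjugate addition sets C1 under ligand control and gives a regiodefined aluminium enolate, whose closed Zimmerman–Traxler aldol with 2 is expected on the face anti to the propargyl arm and, from the fixed E(O)-enolate, gives the anti ketol, setting C5 and C6.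

**Step 4**
Reactants: 9 (2S,3R)-2-[(1S)-1-hydroxy-3-methylbut-3-en-1-yl]-3-methyl-3-[3-(trimethylsilyl)prop-2-yn-1-yl]cyclopentan-1-one
Product: 11 (1R,2S,3R)-2-[(1S)-1-hydroxy-3-methylbut-3-en-1-yl]-3-methyl-1-(propan-2-yl)-3-(prop-2-yn-1-yl)cyclopentan-1-ol, via silylated diol 10 (not isolated)
Conditions: LaCl3·2LiCl (1 equiv), iPrMgCl (3 equiv), THF, −20 → 0 °C; then MeOH, K2CO3, rt
Reagents that add atoms: isopropylmagnesium chloride, CC(C)[Mg]Cl
Why: Lanthanide-promoted Grignard 1,2-addition (which suppresses enolisation and β-hydride reduction) to the chelated β-alkoxy ketone occurs anti to the C5 side chain and sets C4 as the 4β-hydroxy-4α-isopropyl carbinol, after which basic methanolysis cleaves the alkynyl C–Si bond.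

**Step 5**
Reactants: 11 (1R,2S,3R)-2-[(1S)-1-hydroxy-3-methylbut-3-en-1-yl]-3-methyl-1-(propan-2-yl)-3-(prop-2-yn-1-yl)cyclopentan-1-ol; 12 4-methoxybenzoyl chloride
Product: 13 (1S)-1-[(1S,2R,5R)-2-hydroxy-5-methyl-2-(propan-2-yl)-5-(prop-2-yn-1-yl)cyclopentyl]-3-methylbut-3-en-1-yl 4-methoxybenzoate
Conditions: Et3N, DMAP (20 mol %), CH2Cl2, 0 °C → rt
Reagents that add atoms: none
Why: DMAP-catalysed acylation is selective for the secondary C6 hydroxyl because the tertiary C4 hydroxyl does not react with the aroyl chloride; no stereocentre is touched.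

**Step 6**
Reactants: 13 (1S)-1-[(1S,2R,5R)-2-hydroxy-5-methyl-2-(propan-2-yl)-5-(prop-2-yn-1-yl)cyclopentyl]-3-methylbut-3-en-1-yl 4-methoxybenzoate; 14 angelic acid [(2Z)-2-methylbut-2-enoic acid]
Product: 16 (1S)-1-[(1S,2R,5S)-2-hydroxy-5-methyl-5-[(1R)-1-{[(2Z)-2-methylbut-2-enoyl]oxy}prop-2-en-1-yl]-2-(propan-2-yl)cyclopentyl]-3-methylbut-3-en-1-yl 4-methoxybenzoate, via allene 15 (not isolated)
Conditions: [Rh(cod)Cl]2 (2.5 mol %), (R,R)-DIOP (6 mol %; the antipode if it proves to be the matched ligand for 10R), 14 (1.5 equiv), 1,2-dichloroethane, 60 °C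
Reagents that add atoms: none
Why: Proposed new method: a rhodium-catalysed redox-neutral propargylic C–H acyloxylation forms the C10–O bond directly with angelic acid — O–H oxidative addition of the acid to monovalent rhodium gives a trivalent rhodium hydride carboxylate, hydrometalation/β-hydride elimination isomerises the terminal alkyne to allene 15, a second hydrometalation gives a π-allyl rhodium carboxylate, and inner-sphere C–O reductive elimination at the substituted allyl terminus releases the branched ester, with the C2-symmetric diphosphine choosing the C10 face; the closest known reaction type is the rhodium/diphosphine-catalysed coupling of terminal alkynes or allenes with carboxylic acids to branched allylic esters, which has not been shown for a propargylic carbon on a quaternary stereocentre, for isomerisation-prone angelic acid, or as a catalyst-controlled diastereoselective step on a substrate of this kind.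

**Step 7**
Reactants: 16 (1S)-1-[(1S,2R,5S)-2-hydroxy-5-methyl-5-[(1R)-1-{[(2Z)-2-methylbut-2-enoyl]oxy}prop-2-en-1-yl]-2-(propan-2-yl)cyclopentyl]-3-methylbut-3-en-1-yl 4-methoxybenzoate
Product: 17 (3R,3aS,4S,8R,8aS)-3-hydroxy-6,8a-dimethyl-8-{[(2Z)-2-methylbut-2-enoyl]oxy}-3-(propan-2-yl)-1,2,3,3a,4,5,8,8a-octahydroazulen-4-yl 4-methoxybenzoate
Conditions: second-generation Hoveyda–Grubbs catalyst, RuCl2(C21H26N2)(=CH-C6H4-2-OiPr) (5 mol %), toluene (2 mM), 80 °C
Reagents that add atoms: none
Why: Ring-closing metathesis between the vinyl group and the 1,1-disubstituted alkene releases ethene and closes the seven-membered ring with the trisubstituted C8=C9 alkene, the electron-poor trisubstituted angelate alkene being inert to the ruthenium carbene; no stereocentre is formed.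

**Compound list**
1 | 3-methylbut-3-en-1-ol | CC(=C)CCO | starting material
2 | 3-methylbut-3-enal | CC(=C)CC=O | intermediate
3 | 3-ethoxycyclopent-2-en-1-one | CCOC1=CC(=O)CC1 | starting material
4 | (3-bromoprop-1-yn-1-yl)trimethylsilane | C[Si](C)(C)C#CCBr | starting material
5 | [3-(trimethylsilyl)prop-2-yn-1-yl]magnesium bromide (not isolated) | C[Si](C)(C)C#CC[Mg]Br | intermediate
6 | 3-ethoxy-1-[3-(trimethylsilyl)prop-2-yn-1-yl]cyclopent-2-en-1-ol (not isolated) | CCOC1=CC(O)(CC#C[Si](C)(C)C)CC1 | intermediate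
7 | 3-[3-(trimethylsilyl)prop-2-yn-1-yl]cyclopent-2-en-1-one | C[Si](C)(C)C#CCC1=CC(=O)CC1 | intermediate
8 | dimethyl{[(3R)-3-methyl-3-[3-(trimethylsilyl)prop-2-yn-1-yl]cyclopent-1-en-1-yl]oxy}alumane (not isolated) | C[Si](C)(C)C#CC[C@@]1(C)CCC(O[Al](C)C)=C1 | intermediate
9 | (2S,3R)-2-[(1S)-1-hydroxy-3-methylbut-3-en-1-yl]-3-methyl-3-[3-(trimethylsilyl)prop-2-yn-1-yl]cyclopentan-1-one | C[Si](C)(C)C#CC[C@@]1(C)CCC(=O)[C@@H]1[C@H](CC(C)=C)O | intermediate
10 | (1R,2S,3R)-2-[(1S)-1-hydroxy-3-methylbut-3-en-1-yl]-3-methyl-1-(propan-2-yl)-3-[3-(trimethylsilyl)prop-2-yn-1-yl]cyclopentan-1-ol (not isolated) | C[Si](C)(C)C#CC[C@@]1(C)CC[C@@](O)(C(C)C)[C@@H]1[C@H](CC(C)=C)O | intermediate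
11 | (1R,2S,3R)-2-[(1S)-1-hydroxy-3-methylbut-3-en-1-yl]-3-methyl-1-(propan-2-yl)-3-(prop-2-yn-1-yl)cyclopentan-1-ol | C#CC[C@@]1(C)CC[C@@](O)(C(C)C)[C@@H]1[C@H](CC(C)=C)O | intermediate
12 | 4-methoxybenzoyl chloride | COc1ccc(cc1)C(Cl)=O | starting material
13 | (1S)-1-[(1S,2R,5R)-2-hydroxy-5-methyl-2-(propan-2-yl)-5-(prop-2-yn-1-yl)cyclopentyl]-3-methylbut-3-en-1-yl 4-methoxybenzoate | C#CC[C@@]1(C)CC[C@@](O)(C(C)C)[C@@H]1[C@H](CC(C)=C)OC(=O)c1ccc(OC)cc1 | intermediate
14 | angelic acid, (2Z)-2-methylbut-2-enoic acid | C/C=C(/C)C(=O)O | starting material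
15 | allene isomer of 13, C1 bearing a propa-1,2-dien-1-yl group (not isolated) | C=C=C[C@@]1(C)CC[C@@](O)(C(C)C)[C@@H]1[C@H](CC(C)=C)OC(=O)c1ccc(OC)cc1 | intermediate
16 | (1S)-1-[(1S,2R,5S)-2-hydroxy-5-methyl-5-[(1R)-1-{[(2Z)-2-methylbut-2-enoyl]oxy}prop-2-en-1-yl]-2-(propan-2-yl)cyclopentyl]-3-methylbut-3-en-1-yl 4-methoxybenzoate | C/C=C(/C)C(=O)O[C@H](C=C)[C@@]1(C)CC[C@@](O)(C(C)C)[C@@H]1[C@H](CC(C)=C)OC(=O)c1ccc(OC)cc1 | intermediate
17 | (3R,3aS,4S,8R,8aS)-3-hydroxy-6,8a-dimethyl-8-{[(2Z)-2-methylbut-2-enoyl]oxy}-3-(propan-2-yl)-1,2,3,3a,4,5,8,8a-octahydroazulen-4-yl 4-methoxybenzoate | C/C=C(/C)C(=O)O[C@@H]1C=C(C)C[C@H](OC(=O)c2ccc(OC)cc2)[C@@H]2[C@]1(C)CC[C@@]2(O)C(C)C | target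

**Totals**
Total step count: 7. Longest linear sequence: 6 steps (steps 2 to 7, from 3 and 4); step 1 is a one-step side branch.

**Three steps most likely to fail**

Step 6 (the proposed new method). The risks are attack at the unhindered allyl terminus (linear ester) because C10 is neopentyl, low diastereoselection at C10, and Z-to-E isomerisation of the angelate. The fallback uses known chemistry and sets out from 13. Lindlar semi-hydrogenation (H2, Pd/CaCO3 poisoned with Pb(OAc)2, quinoline) gives the allyl compound (1S)-1-[(1S,2R,5R)-2-hydroxy-5-methyl-2-(propan-2-yl)-5-(prop-2-en-1-yl)cyclopentyl]-3-methylbut-3-en-1-yl 4-methoxybenzoate F1. Ring-closing metathesis under the step 7 conditions gives jaeschkeanadiol 6-O-(4-methoxybenzoate) F2. Allylic oxidation with Rh2(cap)4 and t-BuOOH is expected at C10, since C7 is deactivated by the neighbouring aroyloxy group, and gives the 10-oxo enone F3. Luche reduction (NaBH4, CeCl3·7H2O, MeOH) should deliver hydride anti to the C1 methyl and give the 10β-alcohol F4. Mitsunobu esterification with 14 (PPh3, DIAD) inverts C10, and the fallback comes back to the route at 17.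

Step 3. The risks are modest enantioselectivity on the cyclopentenone, inefficient trapping of the aluminium enolate, and limited facial control at C5. Methyl and the propargyl CH2 differ little in size, so the C5 ratio may be no better than about 3:1; the C5 epimer and any syn ketol would be removed by chromatography at 9 or 11. The fallback sets out from 7 and decouples the two events. The same conjugate addition is quenched with Et3SiOTf to give the isolable silyl enol ether triethyl{[(3R)-3-methyl-3-[3-(trimethylsilyl)prop-2-yn-1-yl]cyclopent-1-en-1-yl]oxy}silane F5, whose enantiopurity can be checked. An open-transition-state Mukaiyama aldol with 2 (BF3·OEt2, CH2Cl2, −78 °C, aqueous HCl work-up) then comes back to the route at 9.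

Step 4. The risks are enolisation, retro-aldol or β-hydride reduction in place of isopropyl addition to the hindered ketone, and attack on the wrong face. The fallback sets out from 9. The C6 hydroxyl is silylated (Me3SiCl, imidazole) to give (2S,3R)-3-methyl-2-{(1S)-3-methyl-1-[(trimethylsilyl)oxy]but-3-en-1-yl}-3-[3-(trimethylsilyl)prop-2-yn-1-yl]cyclopentan-1-one F6. The organocerium reagent from iPrLi and CeCl3 (THF, −78 °C) adds under steric, non-chelation control to give the carbinol (1R,2S,3R)-3-methyl-2-{(1S)-3-methyl-1-[(trimethylsilyl)oxy]but-3-en-1-yl}-1-(propan-2-yl)-3-[3-(trimethylsilyl)prop-2-yn-1-yl]cyclopentan-1-ol F7, which is not isolated. K2CO3 in MeOH removes both silyl groups, and the fallback comes back to the route at 11.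

**Further compounds**
F1 | step 6 | (1S)-1-[(1S,2R,5R)-2-hydroxy-5-methyl-2-(propan-2-yl)-5-(prop-2-en-1-yl)cyclopentyl]-3-methylbut-3-en-1-yl 4-methoxybenzoate | C=CC[C@@]1(C)CC[C@@](O)(C(C)C)[C@@H]1[C@H](CC(C)=C)OC(=O)c1ccc(OC)cc1
F2 | step 6 | (3R,3aS,4S,8aR)-3-hydroxy-6,8a-dimethyl-3-(propan-2-yl)-1,2,3,3a,4,5,8,8a-octahydroazulen-4-yl 4-methoxybenzoate | C1C=C(C)C[C@H](OC(=O)c2ccc(OC)cc2)[C@@H]2[C@]1(C)CC[C@@]2(O)C(C)C
F3 | step 6 | (3R,3aS,4S,8aS)-3-hydroxy-6,8a-dimethyl-8-oxo-3-(propan-2-yl)-1,2,3,3a,4,5,8,8a-octahydroazulen-4-yl 4-methoxybenzoate | O=C1C=C(C)C[C@H](OC(=O)c2ccc(OC)cc2)[C@@H]2[C@]1(C)CC[C@@]2(O)C(C)C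
F4 | step 6 | (3R,3aS,4S,8S,8aS)-3,8-dihydroxy-6,8a-dimethyl-3-(propan-2-yl)-1,2,3,3a,4,5,8,8a-octahydroazulen-4-yl 4-methoxybenzoate | O[C@H]1C=C(C)C[C@H](OC(=O)c2ccc(OC)cc2)[C@@H]2[C@]1(C)CC[C@@]2(O)C(C)C
F5 | step 3 | triethyl{[(3R)-3-methyl-3-[3-(trimethylsilyl)prop-2-yn-1-yl]cyclopent-1-en-1-yl]oxy}silane | C[Si](C)(C)C#CC[C@@]1(C)CCC(O[Si](CC)(CC)CC)=C1
F6 | step 4 | (2S,3R)-3-methyl-2-{(1S)-3-methyl-1-[(trimethylsilyl)oxy]but-3-en-1-yl}-3-[3-(trimethylsilyl)prop-2-yn-1-yl]cyclopentan-1-one | C[Si](C)(C)C#CC[C@@]1(C)CCC(=O)[C@@H]1[C@H](CC(C)=C)O[Si](C)(C)C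
F7 | step 4 | (1R,2S,3R)-3-methyl-2-{(1S)-3-methyl-1-[(trimethylsilyl)oxy]but-3-en-1-yl}-1-(propan-2-yl)-3-[3-(trimethylsilyl)prop-2-yn-1-yl]cyclopentan-1-ol | C[Si](C)(C)C#CC[C@@]1(C)CC[C@@](O)(C(C)C)[C@@H]1[C@H](CC(C)=C)O[Si](C)(C)C
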